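**Retrosynthetic overview** (target locants, 1-benzofuran-2-one numbering: O1, C2(=O), C3(=CH2), C3a, C4(OAc), C5(side chain), C6(CH2O-ester), C7, C7a)
- Last: the C6–CH2O methacrylate and the side-chain OH are unmasked (PMB → methacrylate, TBDPS off). Ring B (cyclohexene, tetrasubstituted C5=C6) is closed second, by ring-closing metathesis of two 1,1-disubstituted alkenes on the finished lactone.
- Ring A (γ-lactone) is closed first, at C3–C3a: a phosphonoacetate carbanion tethered through O1 on C7a opens a C3a–C4 trans-oxirane (5-exo, inversion at C3a). The same phosphonate then olefinates formaldehyde to give the C3 methylidene.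
- Enabling feature: the contiguous O1–C7a / C3a / C4–O triad, with the C3a–C3 bond anti to C4–O in the open chain (this equals trans ring fusion plus cis C4–OAc/C3a–C3). It is the retron of an erythro trans-2,3-epoxy alcohol (C7a carbinol, C3a–C4 oxirane); the exocyclic C3=CH2 is the retron of a phosphonate.
- The epoxy alcohol comes from Sharpless kinetic-resolution epoxidation of a dienol, made from a dienal and a 2-(alkoxymethyl)allylzinc. The dienal and the side-chain stereocentre come from (S)-citronellal.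

Key step: step 11

Remark: the SMILES is read as the 3a,7a-trans-fused (3aS,4S,7aR) lactone with C4–OAc cis to the C3a–C3 bond and a (2S) side chain; compounds 1, 7, 9, 10 and 14 are taken as commercial.

**Step 1**
Reactants: 1 (S)-citronellal [(3S)-3,7-dimethyloct-6-enal]
Product: 2 (6S)-8,8-dimethoxy-2,6-dimethyloct-2-ene
Conditions: HC(OMe)3, MeOH, PPTS (cat.), rt
Reagents that add atoms: trimethyl orthoformate, COC(OC)OC
Why: Mild acid-catalysed acetalization masks the aldehyde before the alkene is cleaved, PPTS being weak enough to avoid the carbonyl-ene cyclization of citronellal; the stereocentre is untouched.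

**Step 2**
Reactants: 2 (6S)-8,8-dimethoxy-2,6-dimethyloct-2-ene
Product: 3 (4S)-6,6-dimethoxy-4-methylhexan-1-ol
Conditions: O3, CH2Cl2–MeOH, −78 °C; then NaBH4, −78 °C → rt
Reagents that add atoms: ozone, [O-][O+]=O
Why: Ozonolysis with reductive work-up cleaves the only alkene to the primary alcohol while the acetal survives.

**Step 3**
Reactants: 3 (4S)-6,6-dimethoxy-4-methylhexan-1-ol
Product: 4 tert-butyl{[(4S)-6,6-dimethoxy-4-methylhexyl]oxy}diphenylsilane
Conditions: TBDPSCl, imidazole, DMF, rt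
Reagents that add atoms: tert-butyl(chloro)diphenylsilane, CC(C)(C)[Si](Cl)(c1ccccc1)c1ccccc1
Why: Standard silylation of a primary alcohol gives an ether that survives every later step up to the final fluoride treatment.

**Step 4**
Reactants: 4 tert-butyl{[(4S)-6,6-dimethoxy-4-methylhexyl]oxy}diphenylsilane
Product: 5 (3S)-6-[(tert-butyldiphenylsilyl)oxy]-3-methylhexanal
Conditions: PPTS (cat.), acetone–H2O, 50 °C
Reagents that add atoms: water, O
Why: Mild acid hydrolysis of the dimethyl acetal frees the aldehyde without touching the TBDPS ether.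

**Step 5**
Reactants: 5 (3S)-6-[(tert-butyldiphenylsilyl)oxy]-3-methylhexanal
Product: 6 (3S)-6-[(tert-butyldiphenylsilyl)oxy]-3-methyl-2-methylidenehexanal
Conditions: aq. CH2O (37%), pyrrolidine (10 mol%), propionic acid (10 mol%), i-PrOH, 45 °C
Reagents that add atoms: formaldehyde, C=O
Why: Organocatalytic α-methylenation (enamine Mannich addition, then amine elimination) gives the 2-substituted acrolein; the stereocentre is β to the carbonyl and cannot epimerize.

**Step 6**
Reactants: 6 (3S)-6-[(tert-butyldiphenylsilyl)oxy]-3-methyl-2-methylidenehexanal; 7 (triphenyl-λ5-phosphanylidene)acetaldehyde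
Product: 8 (2E,5S)-8-[(tert-butyldiphenylsilyl)oxy]-5-methyl-4-methylideneoct-2-enal
Conditions: toluene, 80 °C
Reagents that add atoms: none
Why: Wittig olefination with the stabilized formyl ylide extends the aldehyde by two carbons and should give the (E)-enal.

**Step 7**
Reactants: 9 (4-methoxyphenyl)methanol; 10 3-bromo-2-(bromomethyl)prop-1-ene
Product: 11 1-({[2-(bromomethyl)prop-2-en-1-yl]oxy}methyl)-4-methoxybenzene
Conditions: NaH, THF, 0 °C; then 10 (3 equiv), 0 °C → rt
Reagents that add atoms: none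
Why: Williamson mono-etherification of the symmetrical bis-allylic dibromide, used in excess to suppress the bis-ether.

**Step 8**
Reactants: 8 (2E,5S)-8-[(tert-butyldiphenylsilyl)oxy]-5-methyl-4-methylideneoct-2-enal; 11 1-({[2-(bromomethyl)prop-2-en-1-yl]oxy}methyl)-4-methoxybenzene
Product: 12 (5E,8S)-11-[(tert-butyldiphenylsilyl)oxy]-1-[(4-methoxyphenyl)methoxy]-8-methyl-2,7-dimethylideneundec-5-en-4-ol (both C4 epimers)
Conditions: Zn dust, sat. aq. NH4Cl–THF, 0 °C → rt
Reagents that add atoms: none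
Why: Aqueous Barbier allylation (allylzinc 1,2-addition to the enal) forms the carbinol; its configuration is not controlled here and both epimers are expected, to be sorted in step 9.

**Step 9**
Reactants: 12 (5E,8S)-11-[(tert-butyldiphenylsilyl)oxy]-1-[(4-methoxyphenyl)methoxy]-8-methyl-2,7-dimethylideneundec-5-en-4-ol (both C4 epimers)
Product: 13 (1R)-1-[(2R,3R)-3-{(3S)-6-[(tert-butyldiphenylsilyl)oxy]-3-methylhex-1-en-2-yl}oxiran-2-yl]-3-{[(4-methoxyphenyl)methoxy]methyl}but-3-en-1-ol
Conditions: Ti(OiPr)4 (15 mol%), D-(−)-diisopropyl tartrate (20 mol%), t-BuOOH (0.6 equiv), 4 Å MS, CH2Cl2, −20 °C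
Reagents that add atoms: tert-butyl hydroperoxide, CC(C)(C)OO
Why: Sharpless kinetic-resolution epoxidation: with the D-(−)-tartrate the (4R)-carbinol epimer is the fast-reacting one, and its allylic (E)-alkene is epoxidized under reagent control to the erythro (2R,3R)-oxirane; the (4S)-epimer and the homoallylic and remote 1,1-disubstituted alkenes are left.

**Step 10**
Reactants: 13 (1R)-1-[(2R,3R)-3-{(3S)-6-[(tert-butyldiphenylsilyl)oxy]-3-methylhex-1-en-2-yl}oxiran-2-yl]-3-{[(4-methoxyphenyl)methoxy]methyl}but-3-en-1-ol; 14 (diethoxyphosphoryl)acetic acid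
Product: 15 (1R)-1-[(2R,3R)-3-{(3S)-6-[(tert-butyldiphenylsilyl)oxy]-3-methylhex-1-en-2-yl}oxiran-2-yl]-3-{[(4-methoxyphenyl)methoxy]methyl}but-3-en-1-yl (diethoxyphosphoryl)acetate
Conditions: DCC, DMAP (cat.), CH2Cl2, 0 °C
Reagents that add atoms: none
Why: Steglich esterification attaches the nucleophile to the carbinol oxygen (future O1) under neutral conditions that leave the oxirane intact.

**Step 11**
Reactants: 15 (1R)-1-[(2R,3R)-3-{(3S)-6-[(tert-butyldiphenylsilyl)oxy]-3-methylhex-1-en-2-yl}oxiran-2-yl]-3-{[(4-methoxyphenyl)methoxy]methyl}but-3-en-1-yl (diethoxyphosphoryl)acetate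
Product: 17 (4R,5R)-4-[(1S,3S)-6-[(tert-butyldiphenylsilyl)oxy]-1-hydroxy-3-methyl-2-methylidenehexyl]-5-(2-{[(4-methoxyphenyl)methoxy]methyl}prop-2-en-1-yl)-3-methylideneoxolan-2-one, via α-phosphono hydroxy lactone potassium carbanion 16 (not isolated)
Conditions: KOt-Bu (1.05 equiv), THF, −20 °C → rt; then (CH2O)n, 0 °C → rt; aq. NH4Cl
Reagents that add atoms: formaldehyde (from paraformaldehyde), C=O
Why: Proposed new method: KOt-Bu generates the phosphonoacetate carbanion, which attacks the oxirane carbon next to the ester-bearing carbinol in an intramolecular SN2 displacement (closing the lactone by C–C bond formation); the alkoxide set free is protonated by the much more acidic α-phosphono lactone, and the resulting phosphonate carbanion olefinates formaldehyde (Horner–Wadsworth–Emmons) to give the exocyclic methylene. The closest known reactions are the telescoped intramolecular Michael addition/HWE olefination of phosphonoacetates of γ-hydroxy enones and the intermolecular alkylation of phosphonoacetate anions by epoxides (first stage of the Wadsworth–Emmons cyclopropanation); an ester-tethered epoxide opening followed by HWE is not established. The lactone ring closes in the 5-exo-tet mode, with the breaking C–O bond outside the forming ring. The new stereocentre (future C3a) is set by inversion at the oxirane carbon, so the trans-oxirane and erythro carbinol of 15 translate stereospecifically into the trans-β,γ-disubstituted lactone, and the retained carbinol (future C4) ends up cis to the new C–C bond once ring B is closed. The step needs 5-exo attack rather than 6-endo attack at the allylic oxirane carbon, and HWE capture before the γ-oxido phosphonate can transfer phosphorus to oxygen and cyclopropanate; the first is secured by the exo trajectory and the branched 2-alkenyl group shielding the allylic carbon, the second by low temperature and the fast internal proton transfer.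

**Step 12**
Reactants: 17 (4R,5R)-4-[(1S,3S)-6-[(tert-butyldiphenylsilyl)oxy]-1-hydroxy-3-methyl-2-methylidenehexyl]-5-(2-{[(4-methoxyphenyl)methoxy]methyl}prop-2-en-1-yl)-3-methylideneoxolan-2-one
Product: 18 (1S,3S)-6-[(tert-butyldiphenylsilyl)oxy]-1-[(2R,3S)-2-(2-{[(4-methoxyphenyl)methoxy]methyl}prop-2-en-1-yl)-4-methylidene-5-oxooxolan-3-yl]-3-methyl-2-methylidenehexyl acetate
Conditions: Ac2O, pyridine, DMAP (cat.), CH2Cl2, 0 °C → rt
Reagents that add atoms: acetic anhydride, CC(=O)OC(C)=O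
Why: DMAP-catalysed acetylation of the only free hydroxyl installs the target acetate and blocks translactonization to that oxygen.

**Step 13**
Reactants: 18 (1S,3S)-6-[(tert-butyldiphenylsilyl)oxy]-1-[(2R,3S)-2-(2-{[(4-methoxyphenyl)methoxy]methyl}prop-2-en-1-yl)-4-methylidene-5-oxooxolan-3-yl]-3-methyl-2-methylidenehexyl acetate
Product: 19 (3aS,4S,7aR)-5-[(2S)-5-[(tert-butyldiphenylsilyl)oxy]pentan-2-yl]-6-{[(4-methoxyphenyl)methoxy]methyl}-3-methylidene-2-oxo-2,3,3a,4,7,7a-hexahydro-1-benzofuran-4-yl acetate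
Conditions: second-generation Hoveyda–Grubbs-type catalyst RuCl2(=CH-C6H4-2-OiPr)(1,3-di-o-tolylimidazolidin-2-ylidene) (10 mol%), toluene (0.005 M), 80 °C, argon sparge
Reagents that add atoms: none
Why: Ring-closing metathesis of the two 1,1-disubstituted alkenes forms the tetrasubstituted cyclohexene (ring B) without creating a stereocentre; the α-methylene lactone is a bystander, since closure onto it would give a bridgehead alkene or a cyclobutene.

**Step 14**
Reactants: 19 (3aS,4S,7aR)-5-[(2S)-5-[(tert-butyldiphenylsilyl)oxy]pentan-2-yl]-6-{[(4-methoxyphenyl)methoxy]methyl}-3-methylidene-2-oxo-2,3,3a,4,7,7a-hexahydro-1-benzofuran-4-yl acetate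
Product: 20 (3aS,4S,7aR)-5-[(2S)-5-[(tert-butyldiphenylsilyl)oxy]pentan-2-yl]-6-(hydroxymethyl)-3-methylidene-2-oxo-2,3,3a,4,7,7a-hexahydro-1-benzofuran-4-yl acetate
Conditions: DDQ (1.3 equiv), CH2Cl2–pH 7 buffer, 0 °C
Reagents that add atoms: none
Why: Oxidative cleavage of the PMB ether frees the primary allylic alcohol while silyl ether, acetate and both electron-poor alkenes are inert to DDQ.

**Step 15**
Reactants: 20 (3aS,4S,7aR)-5-[(2S)-5-[(tert-butyldiphenylsilyl)oxy]pentan-2-yl]-6-(hydroxymethyl)-3-methylidene-2-oxo-2,3,3a,4,7,7a-hexahydro-1-benzofuran-4-yl acetate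
Product: 21 [(3aS,4S,7aR)-4-(acetyloxy)-5-[(2S)-5-[(tert-butyldiphenylsilyl)oxy]pentan-2-yl]-3-methylidene-2-oxo-2,3,3a,4,7,7a-hexahydro-1-benzofuran-6-yl]methyl 2-methylprop-2-enoate
Conditions: methacryloyl chloride, Et3N, DMAP (cat.), CH2Cl2, 0 °C
Reagents that add atoms: methacryloyl chloride, C=C(C)C(Cl)=O
Why: Acylation of the only free (primary) hydroxyl installs the methacrylate after the metathesis, so that it cannot take part in ring closure.

**Step 16**
Reactants: 21 [(3aS,4S,7aR)-4-(acetyloxy)-5-[(2S)-5-[(tert-butyldiphenylsilyl)oxy]pentan-2-yl]-3-methylidene-2-oxo-2,3,3a,4,7,7a-hexahydro-1-benzofuran-6-yl]methyl 2-methylprop-2-enoate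
Product: 22 [(3aS,4S,7aR)-4-(acetyloxy)-5-[(2S)-5-hydroxypentan-2-yl]-3-methylidene-2-oxo-2,3,3a,4,7,7a-hexahydro-1-benzofuran-6-yl]methyl 2-methylprop-2-enoate (target)
Conditions: HF·pyridine, THF–pyridine, 0 °C → rt
Reagents that add atoms: none
Why: Buffered fluoride desilylation removes the TBDPS group without acyl migration or conjugate addition to the acrylate-type alkenes.

**Compound list**
1 | (S)-citronellal, (3S)-3,7-dimethyloct-6-enal | C[C@@H](CCC=C(C)C)CC=O | starting material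
2 | (6S)-8,8-dimethoxy-2,6-dimethyloct-2-ene | C[C@@H](CCC=C(C)C)CC(OC)OC | intermediate
3 | (4S)-6,6-dimethoxy-4-methylhexan-1-ol | C[C@@H](CCCO)CC(OC)OC | intermediate
4 | tert-butyl{[(4S)-6,6-dimethoxy-4-methylhexyl]oxy}diphenylsilane | C[C@@H](CCCO[Si](c1ccccc1)(c1ccccc1)C(C)(C)C)CC(OC)OC | intermediate
5 | (3S)-6-[(tert-butyldiphenylsilyl)oxy]-3-methylhexanal | C[C@@H](CCCO[Si](c1ccccc1)(c1ccccc1)C(C)(C)C)CC=O | intermediate
6 | (3S)-6-[(tert-butyldiphenylsilyl)oxy]-3-methyl-2-methylidenehexanal | C=C(C=O)[C@@H](C)CCCO[Si](c1ccccc1)(c1ccccc1)C(C)(C)C | intermediate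
7 | (triphenyl-λ5-phosphanylidene)acetaldehyde | O=CC=P(c1ccccc1)(c1ccccc1)c1ccccc1 | starting material
8 | (2E,5S)-8-[(tert-butyldiphenylsilyl)oxy]-5-methyl-4-methylideneoct-2-enal | O=C/C=C/C(=C)[C@@H](C)CCCO[Si](c1ccccc1)(c1ccccc1)C(C)(C)C | intermediate
9 | (4-methoxyphenyl)methanol | COc1ccc(CO)cc1 | starting material
10 | 3-bromo-2-(bromomethyl)prop-1-ene | C=C(CBr)CBr | starting material
11 | 1-({[2-(bromomethyl)prop-2-en-1-yl]oxy}methyl)-4-methoxybenzene | C=C(CBr)COCc1ccc(OC)cc1 | intermediate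
12 | (5E,8S)-11-[(tert-butyldiphenylsilyl)oxy]-1-[(4-methoxyphenyl)methoxy]-8-methyl-2,7-dimethylideneundec-5-en-4-ol, both C4 epimers | C=C(COCc1ccc(OC)cc1)CC(O)/C=C/C(=C)[C@@H](C)CCCO[Si](c1ccccc1)(c1ccccc1)C(C)(C)C | intermediate
13 | (1R)-1-[(2R,3R)-3-{(3S)-6-[(tert-butyldiphenylsilyl)oxy]-3-methylhex-1-en-2-yl}oxiran-2-yl]-3-{[(4-methoxyphenyl)methoxy]methyl}but-3-en-1-ol | C=C([C@@H](C)CCCO[Si](c1ccccc1)(c1ccccc1)C(C)(C)C)[C@H]1O[C@@H]1[C@H](O)CC(=C)COCc1ccc(OC)cc1 | intermediate
14 | (diethoxyphosphoryl)acetic acid | CCOP(=O)(CC(=O)O)OCC | starting material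
15 | (1R)-1-[(2R,3R)-3-{(3S)-6-[(tert-butyldiphenylsilyl)oxy]-3-methylhex-1-en-2-yl}oxiran-2-yl]-3-{[(4-methoxyphenyl)methoxy]methyl}but-3-en-1-yl (diethoxyphosphoryl)acetate | C=C([C@@H](C)CCCO[Si](c1ccccc1)(c1ccccc1)C(C)(C)C)[C@H]1O[C@@H]1[C@H](OC(=O)CP(=O)(OCC)OCC)CC(=C)COCc1ccc(OC)cc1 | intermediate
16 | diethyl [(4R,5R)-4-[(1S,3S)-6-[(tert-butyldiphenylsilyl)oxy]-1-hydroxy-3-methyl-2-methylidenehexyl]-5-(2-{[(4-methoxyphenyl)methoxy]methyl}prop-2-en-1-yl)-2-oxooxolan-3-yl]phosphonate (C3 epimers; formed as its potassium carbanion) | C=C([C@@H](C)CCCO[Si](c1ccccc1)(c1ccccc1)C(C)(C)C)[C@@H](O)[C@H]1C(P(=O)(OCC)OCC)C(=O)O[C@@H]1CC(=C)COCc1ccc(OC)cc1 | intermediate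
17 | (4R,5R)-4-[(1S,3S)-6-[(tert-butyldiphenylsilyl)oxy]-1-hydroxy-3-methyl-2-methylidenehexyl]-5-(2-{[(4-methoxyphenyl)methoxy]methyl}prop-2-en-1-yl)-3-methylideneoxolan-2-one | C=C([C@@H](C)CCCO[Si](c1ccccc1)(c1ccccc1)C(C)(C)C)[C@@H](O)[C@H]1C(=C)C(=O)O[C@@H]1CC(=C)COCc1ccc(OC)cc1 | intermediate
18 | (1S,3S)-6-[(tert-butyldiphenylsilyl)oxy]-1-[(2R,3S)-2-(2-{[(4-methoxyphenyl)methoxy]methyl}prop-2-en-1-yl)-4-methylidene-5-oxooxolan-3-yl]-3-methyl-2-methylidenehexyl acetate | C=C([C@@H](C)CCCO[Si](c1ccccc1)(c1ccccc1)C(C)(C)C)[C@@H](OC(C)=O)[C@H]1C(=C)C(=O)O[C@@H]1CC(=C)COCc1ccc(OC)cc1 | intermediate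
19 | (3aS,4S,7aR)-5-[(2S)-5-[(tert-butyldiphenylsilyl)oxy]pentan-2-yl]-6-{[(4-methoxyphenyl)methoxy]methyl}-3-methylidene-2-oxo-2,3,3a,4,7,7a-hexahydro-1-benzofuran-4-yl acetate | COc1ccc(COCC2=C([C@@H](C)CCCO[Si](c3ccccc3)(c3ccccc3)C(C)(C)C)[C@@H](OC(C)=O)[C@H]3C(=C)C(=O)O[C@@H]3C2)cc1 | intermediate
20 | (3aS,4S,7aR)-5-[(2S)-5-[(tert-butyldiphenylsilyl)oxy]pentan-2-yl]-6-(hydroxymethyl)-3-methylidene-2-oxo-2,3,3a,4,7,7a-hexahydro-1-benzofuran-4-yl acetate | OCC1=C([C@@H](C)CCCO[Si](c2ccccc2)(c2ccccc2)C(C)(C)C)[C@@H](OC(C)=O)[C@H]2C(=C)C(=O)O[C@@H]2C1 | intermediate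
21 | [(3aS,4S,7aR)-4-(acetyloxy)-5-[(2S)-5-[(tert-butyldiphenylsilyl)oxy]pentan-2-yl]-3-methylidene-2-oxo-2,3,3a,4,7,7a-hexahydro-1-benzofuran-6-yl]methyl 2-methylprop-2-enoate | C=C(C)C(=O)OCC1=C([C@@H](C)CCCO[Si](c2ccccc2)(c2ccccc2)C(C)(C)C)[C@@H](OC(C)=O)[C@H]2C(=C)C(=O)O[C@@H]2C1 | intermediate
22 | [(3aS,4S,7aR)-4-(acetyloxy)-5-[(2S)-5-hydroxypentan-2-yl]-3-methylidene-2-oxo-2,3,3a,4,7,7a-hexahydro-1-benzofuran-6-yl]methyl 2-methylprop-2-enoate | C=C(C)C(=O)OCC1=C([C@@H](C)CCCO)[C@@H](OC(C)=O)[C@H]2C(=C)C(=O)O[C@@H]2C1 | target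

Total step count: 16. Longest linear sequence: 15 steps (steps 1–6 and 8–16).

**Steps most likely to fail**

1. Step 11 (proposed new method). The tethered carbanion may not reach the oxirane (the ester must adopt its less favoured conformation), it may attack the allylic oxirane carbon (6-endo), or on warming the γ-oxido phosphonate may transfer phosphorus to oxygen and close a cyclopropane. The fallback uses known reaction types, sets out from 12 and comes back at 18. Kinetic resolution with the opposite tartrate (Ti(OiPr)4, L-(+)-diisopropyl tartrate, t-BuOOH) consumes the (4S)-epimer and leaves (4R,5E,8S)-11-[(tert-butyldiphenylsilyl)oxy]-1-[(4-methoxyphenyl)methoxy]-8-methyl-2,7-dimethylideneundec-5-en-4-ol F1. DCC esterification with 14 gives the corresponding (diethoxyphosphoryl)acetate F2, and diazo transfer (p-ABSA, DBU, MeCN) gives the diazo(diethoxyphosphoryl)acetate F3. Rh2(OAc)4-catalysed intramolecular cyclopropanation of the (E)-alkene (benzene, 80 °C) closes the lactone at the same carbon–carbon bond, syn across the alkene and with the carbinol substituent exo, to give the cyclopropane-fused phosphono lactone F4. Homoconjugate acetolysis (CsOAc, AcOH, DMSO, 60 °C) should open the doubly activated cyclopropane at its allylic carbon with inversion to the acetoxy α-phosphono lactone F5. HWE olefination with aqueous formaldehyde and K2CO3 then gives 18.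

2. Step 13. Ring closure may stall through steric congestion at the 1,1-disubstituted alkene flanked by two branched carbons, leaving catalyst decomposition and intermolecular metathesis at the unhindered alkene to compete. The fallback sets out from 15 and comes back at 19. Step 11 is run without formaldehyde and 16 is isolated after aqueous quench. Metathesis with the same ruthenium catalyst is then done on 16, where the free allylic hydroxyl can assist the catalyst and neither an acrylate-type alkene nor an allylic acetate is present; this gives the bicyclic hydroxy phosphono lactone F6. HWE olefination (K2CO3, aq. CH2O, THF) gives the bicyclic hydroxy α-methylene lactone F7, and acetylation (Ac2O, pyridine, DMAP) gives 19.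

3. Step 9. The acid-labile alkenyl oxirane may be opened or rearranged by the titanium alkoxide species, and discrimination between the carbinol epimers may erode as conversion rises. The fallback sets out from 8 and comes back at 13. Organocatalytic epoxidation of the enal (aq. H2O2, CH2Cl2, with the (S)-configured α,α-diphenylprolinol trimethylsilyl ether, the enantiomer expected to deliver the (2S,3R)-oxirane) gives the trans-epoxy aldehyde (2S,3R)-3-{(3S)-6-[(tert-butyldiphenylsilyl)oxy]-3-methylhex-1-en-2-yl}oxirane-2-carbaldehyde F8 under reagent control. Barbier allylation with 11 (Zn dust, sat. aq. NH4Cl–THF) then gives 13; the erythro adduct is expected from Felkin–Anh addition, and the threo epimer is removed by chromatography.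

**Further compounds**
F1 | step 11 | (4R,5E,8S)-11-[(tert-butyldiphenylsilyl)oxy]-1-[(4-methoxyphenyl)methoxy]-8-methyl-2,7-dimethylideneundec-5-en-4-ol | C=C(COCc1ccc(OC)cc1)C[C@@H](O)/C=C/C(=C)[C@@H](C)CCCO[Si](c1ccccc1)(c1ccccc1)C(C)(C)C
F2 | step 11 | (4R,5E,8S)-11-[(tert-butyldiphenylsilyl)oxy]-1-[(4-methoxyphenyl)methoxy]-8-methyl-2,7-dimethylideneundec-5-en-4-yl (diethoxyphosphoryl)acetate | C=C(COCc1ccc(OC)cc1)C[C@@H](OC(=O)CP(=O)(OCC)OCC)/C=C/C(=C)[C@@H](C)CCCO[Si](c1ccccc1)(c1ccccc1)C(C)(C)C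
F3 | step 11 | (4R,5E,8S)-11-[(tert-butyldiphenylsilyl)oxy]-1-[(4-methoxyphenyl)methoxy]-8-methyl-2,7-dimethylideneundec-5-en-4-yl diazo(diethoxyphosphoryl)acetate | C=C(COCc1ccc(OC)cc1)C[C@@H](OC(=O)C(=[N+]=[N-])P(=O)(OCC)OCC)/C=C/C(=C)[C@@H](C)CCCO[Si](c1ccccc1)(c1ccccc1)C(C)(C)C
F4 | step 11 | diethyl [(1S,4R,5R,6R)-6-{(3S)-6-[(tert-butyldiphenylsilyl)oxy]-3-methylhex-1-en-2-yl}-4-(2-{[(4-methoxyphenyl)methoxy]methyl}prop-2-en-1-yl)-2-oxo-3-oxabicyclo[3.1.0]hexan-1-yl]phosphonate | CCOP(=O)(OCC)[C@]12C(=O)O[C@H](CC(=C)COCc3ccc(OC)cc3)[C@H]1[C@@H]2C(=C)[C@@H](C)CCCO[Si](c1ccccc1)(c1ccccc1)C(C)(C)C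
F5 | step 11 | (1S,3S)-6-[(tert-butyldiphenylsilyl)oxy]-1-[(2R,3S)-4-(diethoxyphosphoryl)-2-(2-{[(4-methoxyphenyl)methoxy]methyl}prop-2-en-1-yl)-5-oxooxolan-3-yl]-3-methyl-2-methylidenehexyl acetate (C4 epimers) | C=C([C@@H](C)CCCO[Si](c1ccccc1)(c1ccccc1)C(C)(C)C)[C@@H](OC(C)=O)[C@H]1C(P(=O)(OCC)OCC)C(=O)O[C@@H]1CC(=C)COCc1ccc(OC)cc1
F6 | step 13 | diethyl [(3aR,4S,7aR)-5-[(2S)-5-[(tert-butyldiphenylsilyl)oxy]pentan-2-yl]-4-hydroxy-6-{[(4-methoxyphenyl)methoxy]methyl}-2-oxo-2,3,3a,4,7,7a-hexahydro-1-benzofuran-3-yl]phosphonate (C3 epimers) | COc1ccc(COCC2=C([C@@H](C)CCCO[Si](c3ccccc3)(c3ccccc3)C(C)(C)C)[C@@H](O)[C@H]3C(P(=O)(OCC)OCC)C(=O)O[C@@H]3C2)cc1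
F7 | step 13 | (3aR,4S,7aR)-5-[(2S)-5-[(tert-butyldiphenylsilyl)oxy]pentan-2-yl]-4-hydroxy-6-{[(4-methoxyphenyl)methoxy]methyl}-3-methylidene-3a,4,7,7a-tetrahydro-1-benzofuran-2(3H)-one | COc1ccc(COCC2=C([C@@H](C)CCCO[Si](c3ccccc3)(c3ccccc3)C(C)(C)C)[C@@H](O)[C@H]3C(=C)C(=O)O[C@@H]3C2)cc1
F8 | step 9 | (2S,3R)-3-{(3S)-6-[(tert-butyldiphenylsilyl)oxy]-3-methylhex-1-en-2-yl}oxirane-2-carbaldehyde | O=C[C@H]1O[C@@H]1C(=C)[C@@H](C)CCCO[Si](c1ccccc1)(c1ccccc1)C(C)(C)C
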